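**Retrosynthetic overview**
1. The ten-membered ring is opened at C4=C5 by ring-closing metathesis, giving an acyclic bis-oxirane with a methacryloyl ketone and a butenyl chain; the carbocycle is formed last.
2. Both oxiranes come from one flask operation on an (E,E)-skipped dienol: two hydroxyl-directed Ti/tartrate epoxidations in sequence. The C12 carbinol is cis to C9 and the C15 carbinol trans to C9, so the two allylic alcohols need opposite tartrates: L-(+)-DIPT for C8=C11, then D-(−)-DIPT for C1=C10.
3. The skipped diene comes from Cu-catalysed anti-carbomagnesiation of a propargylic alcohol with MeMgBr, followed by allylation with an (E)-allylic chloride.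
4. The alkynol comes from methacrolein, propargyl bromide and formaldehyde; the allylic chloride from chloroprene and butenylmagnesium bromide via a vinyl oxirane.
5. Ring order: the two oxiranes together (step 9), then the carbocycle (step 12).

Assumption: locants follow the target ring — C1 (oxirane carbon bearing C15H2OAc), C2, C3, C4=C5(CH3), C6 (C=O), C7, C8 (spiro oxirane carbon), C9, C10 (oxirane CH), exocyclic C11 (CH3 and C12H2OAc); all intermediates carrying the C6 carbinol stereocentre are used as inconsequential epimer mixtures.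

**Step 1**
Reactants: 1 methacrolein (2-methylprop-2-enal); 2 propargyl bromide (3-bromoprop-1-yne)
Product: 3 rac-2-methylhex-1-en-5-yn-3-ol
Conditions: Zn dust, THF/sat. aq. NH4Cl, 0 °C to rt
Reagents that add atoms: none
Why: Zinc Barbier propargylation, in which the allenylzinc formed in situ adds through its γ-carbon (SE2') to the aldehyde to give the homopropargylic alcohol; the racemic carbinol (future C6) is erased by oxidation in step 11.

**Step 2**
Reactants: 3 rac-2-methylhex-1-en-5-yn-3-ol
Product: 4 rac-tert-butyl(dimethyl)[(2-methylhex-1-en-5-yn-3-yl)oxy]silane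
Conditions: TBSCl, imidazole, DMF, rt
Reagents that add atoms: tert-butyl(chloro)dimethylsilane CC(C)(C)[Si](C)(C)Cl
Why: Imidazole-promoted silylation masks the secondary alcohol so that it neither quenches the organometallics of steps 3 and 8 nor directs an epoxidation in step 9.

**Step 3**
Reactants: 4 rac-tert-butyl(dimethyl)[(2-methylhex-1-en-5-yn-3-yl)oxy]silane
Product: 6 rac-5-[(tert-butyldimethylsilyl)oxy]-6-methylhept-6-en-2-yn-1-ol, via lithium acetylide 5 (not isolated)
Conditions: n-BuLi, THF, −78 °C; then (CH2O)n, −78 °C to rt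
Reagents that add atoms: paraformaldehyde (formaldehyde) C=O
Why: Deprotonation of the terminal alkyne and 1,2-addition of the acetylide to formaldehyde (alkyne hydroxymethylation) installs C12 as a propargylic alcohol.

**Step 4**
Reactants: 7 chloroprene (2-chlorobuta-1,3-diene); 8 but-3-en-1-ylmagnesium bromide
Product: 9 3-methylidenehepta-1,6-diene
Conditions: NiCl2(Ph2PCH2CH2CH2PPh2) (1 mol%), Et2O/THF, 0 °C to rt
Reagents that add atoms: none
Why: Kumada–Tamao–Corriu coupling of the vinylic C–Cl bond with a primary alkyl Grignard reagent, the chelating diphosphine suppressing β-hydride elimination.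

**Step 5**
Reactants: 9 3-methylidenehepta-1,6-diene
Product: 10 rac-2-(but-3-en-1-yl)-2-ethenyloxirane
Conditions: mCPBA (1.0 equiv), NaHCO3, CH2Cl2, 0 °C
Reagents that add atoms: 3-chloroperoxybenzoic acid OOC(=O)c1cccc(Cl)c1
Why: Prilezhaev epoxidation is fastest at the most electron-rich, 1,1-disubstituted double bond (as with isoprene), and the minor regioisomeric oxiranes are removed by distillation.

**Step 6**
Reactants: 10 rac-2-(but-3-en-1-yl)-2-ethenyloxirane
Product: 11 (2E)-2-(but-3-en-1-yl)-4-chlorobut-2-en-1-ol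
Conditions: TiCl4 (1.0 equiv), CH2Cl2, −90 °C; aq. NaHCO3 work-up
Reagents that add atoms: titanium tetrachloride Cl[Ti](Cl)(Cl)Cl
Why: Lewis-acid-mediated conjugate (SN2') opening of the vinyl oxirane by chloride, which, as for isoprene monoxide, gives the E allylic chloride with CH2OH trans to CH2Cl.

**Step 7**
Reactants: 11 (2E)-2-(but-3-en-1-yl)-4-chlorobut-2-en-1-ol
Product: 12 {[(2E)-2-(but-3-en-1-yl)-4-chlorobut-2-en-1-yl]oxy}(triethyl)silane
Conditions: TESCl, imidazole, CH2Cl2, 0 °C
Reagents that add atoms: chlorotriethylsilane CC[Si](Cl)(CC)CC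
Why: Silylation gives a fluoride-labile primary TES ether that keeps the C15 oxygen from binding titanium until it is released on purpose in step 9.

**Step 8**
Reactants: 6 rac-5-[(tert-butyldimethylsilyl)oxy]-6-methylhept-6-en-2-yn-1-ol; 12 {[(2E)-2-(but-3-en-1-yl)-4-chlorobut-2-en-1-yl]oxy}(triethyl)silane
Product: 14 (2E,5E)-3-{2-[(tert-butyldimethylsilyl)oxy]-3-methylbut-3-en-1-yl}-2-methyl-6-{[(triethylsilyl)oxy]methyl}deca-2,5,9-trien-1-ol, via alkenylmagnesium bromide 13 (not isolated)
Conditions: MeMgBr (2.5 equiv), CuI (10 mol%), THF, 0 °C to rt; then 12, −30 °C to rt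
Reagents that add atoms: methylmagnesium bromide C[Mg]Br
Why: Duboudin–Jousseaume copper-catalysed anti-carbomagnesiation of the propargylic alkoxide puts CH3 on the carbinol-bearing alkyne carbon (C11) and magnesium on C8 cis to CH2O (five-membered chelate), and copper-catalysed SN2 allylation at the unhindered primary C–Cl (its γ-carbon is fully substituted) then joins C8 to C9 with retention of both olefin geometries, so C12 ends cis to C9 and C15 trans to C9.

**Step 9**
Reactants: 14 (2E,5E)-3-{2-[(tert-butyldimethylsilyl)oxy]-3-methylbut-3-en-1-yl}-2-methyl-6-{[(triethylsilyl)oxy]methyl}deca-2,5,9-trien-1-ol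
Product: 18 {(2R,3R)-3-[((2S,3S)-3-(acetoxymethyl)-2-{2-[(tert-butyldimethylsilyl)oxy]-3-methylbut-3-en-1-yl}-3-methyloxiran-2-yl)methyl]-2-(but-3-en-1-yl)oxiran-2-yl}methyl acetate, via epoxy alcohol 15 (not isolated), via epoxy diol 16 (not isolated), via bis-oxirane diol 17 (not isolated)
Conditions: Ti(OiPr)4 (5 mol%), L-(+)-DIPT (6 mol%), t-BuOOH (1.05 equiv), 4 Å MS, CH2Cl2, −25 °C; then TBAF (1.1 equiv), −25 °C; then Ti(OiPr)4 (50 mol%), D-(−)-DIPT (65 mol%), t-BuOOH (1.5 equiv), −25 °C; then P(OMe)3, Et3N, DMAP, Ac2O, 0 °C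
Reagents that add atoms: tert-butyl hydroperoxide CC(C)(C)OO; acetic anhydride CC(=O)OC(C)=O
Why: Proposed new method: a one-flask sequence of two Katsuki–Sharpless titanium–tartrate epoxidations (closest known chemistry: catalytic Sharpless asymmetric epoxidation of tetra- and trisubstituted primary allylic alcohols with in situ acylation), in which L-(+)-DIPT first epoxidises only the free C8=C11 allylic alcohol (the C15 silyl ether cannot bind titanium) to set 8S,11S, fluoride then frees C15-OH (primary TES is far more labile than the secondary TBS ether) after the first hydroperoxide charge is spent, and a tenfold excess of D-(−)-DIPT overrides the residual L-ligand (positive non-linear effect) to epoxidise C1=C10 to 1R,10R; each oxygen transfer is syn-stereospecific, so the two E olefins fix the relative configuration within each oxirane, and any minor facial isomer is a separable diastereomer.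

**Step 10**
Reactants: 18 bis-oxirane diacetate silyl ether
Product: 19 {(2R,3R)-3-[((2R,3S)-3-(acetoxymethyl)-2-(2-hydroxy-3-methylbut-3-en-1-yl)-3-methyloxiran-2-yl)methyl]-2-(but-3-en-1-yl)oxiran-2-yl}methyl acetate (spatial arrangement as in 18; C6 epimers)
Conditions: TBAF, AcOH (1:1), THF, rt
Reagents that add atoms: none
Why: Acetic-acid-buffered fluoride cleaves the remaining secondary silyl ether (Si–F bond formation) without touching the acetates or the oxiranes.

**Step 11**
Reactants: 19 secondary allylic alcohol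
Product: 20 {(2R,3R)-3-[((2S,3S)-3-(acetoxymethyl)-3-methyl-2-(3-methyl-2-oxobut-3-en-1-yl)oxiran-2-yl)methyl]-2-(but-3-en-1-yl)oxiran-2-yl}methyl acetate
Conditions: Dess–Martin periodinane, NaHCO3, CH2Cl2, 0 °C to rt
Reagents that add atoms: none
Why: Dess–Martin oxidation under buffered neutral conditions gives the methacryloyl ketone, removes the epimeric C6 centre, and avoids base that would open the β,γ-oxirane by elimination.

**Step 12**
Reactants: 20 acyclic bis-oxirane enone
Product: 21 target: (4Z)-ten-membered enone with (1R,10R)-1,10-oxirane (C15H2OAc on C1) and (8S,11S)-spiro-oxirane (CH3 and C12H2OAc on C11)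
Conditions: second-generation Hoveyda–Grubbs catalyst [RuCl2(H2IMes)(=CH–C6H4-2-OiPr)] (10 mol%), 1,4-benzoquinone (20 mol%), toluene (1 mM), 80 °C
Reagents that add atoms: none
Why: Ring-closing metathesis between the monosubstituted olefin (C4) and the methacryloyl olefin (C5) at high dilution closes the ten-membered ring as the trisubstituted enone, whose Z geometry is the only strain-tolerable one in a ten-membered cycloalkenone, and leaves all four oxirane stereocentres untouched.

**Compound list**
1 | methacrolein (2-methylprop-2-enal) | CC(=C)C=O | starting material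
2 | propargyl bromide (3-bromoprop-1-yne) | BrCC#C | starting material
3 | rac-2-methylhex-1-en-5-yn-3-ol | C=C(C)C(O)CC#C | intermediate
4 | rac-tert-butyl(dimethyl)[(2-methylhex-1-en-5-yn-3-yl)oxy]silane | C=C(C)C(O[Si](C)(C)C(C)(C)C)CC#C | intermediate
5 | rac-[4-(tert-butyldimethylsilyloxy)-5-methylhex-5-en-1-yn-1-yl]lithium | C=C(C)C(O[Si](C)(C)C(C)(C)C)CC#C[Li] | intermediate (not isolated)
6 | rac-5-[(tert-butyldimethylsilyl)oxy]-6-methylhept-6-en-2-yn-1-ol | C=C(C)C(O[Si](C)(C)C(C)(C)C)CC#CCO | intermediate
7 | chloroprene (2-chlorobuta-1,3-diene) | C=CC(Cl)=C | starting material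
8 | but-3-en-1-ylmagnesium bromide | C=CCC[Mg]Br | starting material
9 | 3-methylidenehepta-1,6-diene | C=CC(=C)CCC=C | intermediate
10 | rac-2-(but-3-en-1-yl)-2-ethenyloxirane | C=CC1(CCC=C)CO1 | intermediate
11 | (2E)-2-(but-3-en-1-yl)-4-chlorobut-2-en-1-ol | OC/C(CCC=C)=C/CCl | intermediate
12 | {[(2E)-2-(but-3-en-1-yl)-4-chlorobut-2-en-1-yl]oxy}(triethyl)silane | CC[Si](CC)(CC)OC/C(CCC=C)=C/CCl | intermediate
13 | alkenylmagnesium bromide from anti-addition of MeMgBr to 6 (MgBr on C8 cis to CH2OMgBr on C11) | Br[Mg]OC/C(C)=C(/CC(O[Si](C)(C)C(C)(C)C)C(C)=C)[Mg]Br | intermediate (not isolated)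
14 | (2E,5E)-3-{2-[(tert-butyldimethylsilyl)oxy]-3-methylbut-3-en-1-yl}-2-methyl-6-{[(triethylsilyl)oxy]methyl}deca-2,5,9-trien-1-ol | OC/C(C)=C(/CC(O[Si](C)(C)C(C)(C)C)C(C)=C)\C/C=C(/CO[Si](CC)(CC)CC)CCC=C | intermediate
15 | [(2S,3S)-3-{2-[(tert-butyldimethylsilyl)oxy]-3-methylbut-3-en-1-yl}-2-methyl-3-{(2E)-3-[(triethylsilyloxy)methyl]hepta-2,6-dien-1-yl}oxiran-2-yl]methanol | C=C(C)C(O[Si](C)(C)C(C)(C)C)C[C@]1(C/C=C(/CO[Si](CC)(CC)CC)CCC=C)O[C@@]1(C)CO | intermediate (not isolated)
16 | [(2S,3S)-3-{2-[(tert-butyldimethylsilyl)oxy]-3-methylbut-3-en-1-yl}-3-[(2E)-3-(hydroxymethyl)hepta-2,6-dien-1-yl]-2-methyloxiran-2-yl]methanol | C=C(C)C(O[Si](C)(C)C(C)(C)C)C[C@]1(C/C=C(/CO)CCC=C)O[C@@]1(C)CO | intermediate (not isolated)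
17 | {(2R,3R)-2-(but-3-en-1-yl)-3-[((2S,3S)-2-{2-[(tert-butyldimethylsilyl)oxy]-3-methylbut-3-en-1-yl}-3-(hydroxymethyl)-3-methyloxiran-2-yl)methyl]oxiran-2-yl}methanol | C=C(C)C(O[Si](C)(C)C(C)(C)C)C[C@]2(C[C@H]1O[C@@]1(CO)CCC=C)O[C@@]2(C)CO | intermediate (not isolated)
18 | {(2R,3R)-3-[((2S,3S)-3-(acetoxymethyl)-2-{2-[(tert-butyldimethylsilyl)oxy]-3-methylbut-3-en-1-yl}-3-methyloxiran-2-yl)methyl]-2-(but-3-en-1-yl)oxiran-2-yl}methyl acetate | C=C(C)C(O[Si](C)(C)C(C)(C)C)C[C@]2(C[C@H]1O[C@@]1(COC(C)=O)CCC=C)O[C@@]2(C)COC(C)=O | intermediate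
19 | secondary alcohol of 18 (C6-OH in place of C6-OTBS; oxirane carbons arranged as in 18) | C=C(C)C(O)C[C@]2(C[C@H]1O[C@@]1(COC(C)=O)CCC=C)O[C@@]2(C)COC(C)=O | intermediate
20 | {(2R,3R)-3-[((2S,3S)-3-(acetoxymethyl)-3-methyl-2-(3-methyl-2-oxobut-3-en-1-yl)oxiran-2-yl)methyl]-2-(but-3-en-1-yl)oxiran-2-yl}methyl acetate | C=C(C)C(=O)C[C@]2(C[C@H]1O[C@@]1(COC(C)=O)CCC=C)O[C@@]2(C)COC(C)=O | intermediate
21 | CNP0185847.4: (4Z)-ten-membered enone, (1R,10R)-1,10-oxirane, (8S,11S)-spiro-oxirane, 12,15-diacetate | CC(=O)OC[C@]12CC/C=C(/C)C(=O)C[C@]3(C[C@H]1O2)O[C@@]3(C)COC(C)=O | target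

**Totals**
Total steps: 12. Longest linear sequence: 9 steps (from 7 and 8, steps 4 to 12); the other branch (from 1 and 2) is 8 steps.

**Steps most likely to fail, each with a fallback**

Step 12 (metathesis onto an electron-poor 1,1-disubstituted enone to close a ten-membered ring). The fallback sets out from 19. Ring-closing metathesis is run on the free allylic alcohol, whose hydroxyl speeds carbene loading onto the hindered olefin, using second-generation Grubbs catalyst [RuCl2(H2IMes)(PCy3)(=CHPh)] in dilute CH2Cl2 at reflux. This gives the ten-membered allylic alcohol F1. Dess–Martin oxidation of F1 then comes back to the route at 21.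

Step 9 (one-flask change of tartrate). The fallback sets out from 14 and gives up the second directed epoxidation. Catalytic Sharpless epoxidation with L-(+)-DIPT and in situ acetylation gives the isolated mono-oxirane acetate F2. The C1=C10 olefin is then epoxidised without any directing hydroxyl by Shi's D-fructose-derived ketone with KHSO5 (Oxone, 2KHSO5·KHSO4·K2SO4) and K2CO3 in MeCN/dimethoxymethane/water at 0 °C. The spiro transition state places the olefinic hydrogen in the hindered quadrant, the same face that D-(−)-tartrate selects, and gives the bis-oxirane silyl ether F3. Buffered TBAF at −20 °C removes the primary TES group to give the primary alcohol F4, and acetylation (Ac2O, pyridine) comes back to the route at 18.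

Step 8 (SN2 against SN2' selectivity and stability of the chelated alkenyl Grignard). The fallback sets out from 13. Transmetalation with ZnCl2 gives the alkenylzinc chloride F5. Pd(PPh3)4-catalysed alkenyl–allyl (Negishi) coupling with 12 goes through a π-allyl palladium intermediate, which is attacked at its unsubstituted terminus with retention of olefin geometry, and comes back to the route at 14.

**Further compounds**
F1 | step 12 | ten-membered allylic alcohol: 21 with C6-OH in place of the ketone (C6 epimers) | CC(=O)OC[C@]12CC/C=C(/C)C(O)C[C@]3(C[C@H]1O2)O[C@@]3(C)COC(C)=O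
F2 | step 9 | mono-oxirane acetate: acetate of 15 | C=C(C)C(O[Si](C)(C)C(C)(C)C)C[C@]1(C/C=C(/CO[Si](CC)(CC)CC)CCC=C)O[C@@]1(C)COC(C)=O
F3 | step 9 | bis-oxirane silyl ether: 18 with C15-OTES in place of C15-OAc | C=C(C)C(O[Si](C)(C)C(C)(C)C)C[C@]2(C[C@H]1O[C@@]1(CO[Si](CC)(CC)CC)CCC=C)O[C@@]2(C)COC(C)=O
F4 | step 9 | primary alcohol: 18 with C15-OH in place of C15-OAc | C=C(C)C(O[Si](C)(C)C(C)(C)C)C[C@]2(C[C@H]1O[C@@]1(CO)CCC=C)O[C@@]2(C)COC(C)=O
F5 | step 8 | alkenylzinc chloride from 13 (ZnCl on C8 cis to CH2OZnCl) | Cl[Zn]OC/C(C)=C(/CC(O[Si](C)(C)C(C)(C)C)C(C)=C)[Zn]Cl
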